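**Assumptions.** The SMILES is read as the (2Z)-2-methylbut-2-enoate (angelate) of the cis-(3S,4R)-piperidinol. Compounds 1, 2 and 13 are taken as commercially available. The sense of induction of the ruthenium catalyst in step 4 is assigned by analogy with the hydrogenation of 2-substituted cyclohexanones; if the opposite sense is found, the mirror-image catalyst is used and nothing else changes.

## Structural features

The target is a 5,7-dihydroxy-2-methylchromen-4-one (benzene ring A fused to pyranone ring C) whose C8 is bonded to C4' of a 1-methylpiperidine, and O3' of that piperidine carries a (2Z)-2-methylbut-2-enoyl (angeloyl) group. C3' (S) and C4' (R) are adjacent and cis, so in the chair with the aryl group equatorial the C3'–O bond is axial; this is the less stable diastereomer and it has to be made in one absolute sense. The aryl carbon C8 lies between C7–OH and C8a–O1, so the C8–C4' bond joins a doubly ortho-substituted arene to a ring carbon, and because ring A is a phloroglucinol, C6 competes with C8 in any electrophilic attachment. The fragile groups are the Z-enoate (isomerisation to the E-tiglate by nucleophiles or halide acids, reduction, cleavage by base), the acidic 7-OH and the chelated 5-OH, and the tertiary amine beta to O3' (aziridinium formation whenever O3' becomes a leaving group). The real difficulty is the cis C3'/C4' pair next to the hindered aryl group, under absolute control, together with the timing of the angelate. The key step exploits two features of the piperidine: C4' is alpha to C3', so at the C3' ketone level the C4'–H is enolisable and C4' can equilibrate while C3' is reduced; and N1', C3'–O and C4'–aryl stand exactly as in a 4-arylpyridin-3-ol, so the saturated ring can be drawn from a flat pyridine.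

## Logic of the disconnections

In one sentence: the route rests on the hydrogenative dynamic kinetic resolution of racemic, C4'-labile ketone 6, which is funnelled into the single cis-(3S,4R) alcohol 7.

**15 to 14.** The O7–H bond is traced back to an O7–Si bond. The only acidic, non-chelated phenol must be masked while O3' is acylated. The gain is a chemoselective acylation. The demand is a desilylation that is nearly neutral and cold, so that neither the ester nor the Z-alkene is touched.

**14 to 12 and 13.** The acyl C–O3' ester bond is cut. Cutting here brings the Z-enoate in after every hot, acidic, basic or reducing step. The gain is that 13 is used intact and the stereocentres are already in place. The demand is acylation of a hindered axial alcohol with retention at C3' and without Z to E isomerisation.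

**12 to 11.** The O7–Si bond is cut. The reason is the acidity difference between O7–H, the chelated O5–H and the aliphatic O3'–H. The gain is a one-step differentiation of three hydroxyl groups. The demand is that a bulky silyl chloride reacts only with the phenoxide.

**11 to 10.** The O5–H and O7–H bonds are traced back to O–CH3 bonds. Methyl ethers are the only phenol masks that survive the Lewis acid, enolate and acid steps before them. The gain is robustness. The demand is that the harsh ether cleavage comes before the ester exists.

**10 to 8 (through 9).** In ring C the O1–C2 and C2–C3 bonds are cut, which removes C2 and its methyl group as a two-carbon ester. The gain is that the pyranone comes from an ortho-hydroxyaryl methyl ketone, and the free phenol of 8 decides that the piperidine ends at C8 and not at C6. The demand is a Claisen condensation and cyclodehydration that leave C3' and C4' alone.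

**8 to 7.** The aryl–acetyl bond (later C4a–C4) and the O3'–acetyl bond are cut, and the free phenol is traced back to its methyl ether. The arene of 7 is locally symmetric, so acylation has no regiochemical question. The gain is a simple, symmetric aryl group through the key step. The demand is that the ether flanked by both neighbours is the one cleaved.

**7 to 6 (key).** The C3'–H bond is cut, so that C3' becomes a carbonyl and C4' a stereolabile alpha carbon. Both stereocentres disappear together. The gain is that an enantiopure cis pair comes from a racemate, with no resolution and no inversion step. The demands are that epimerisation at C4' is faster than reduction, that the catalyst selects one enantiomer, and that hydride enters along the equatorial direction.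

**6 to 4 (through 5).** The C–H bonds at C2', C5' and C6', and after tautomerisation at C4', are cut back to a pyridinium ring. The gain is that the positions of nitrogen, oxygen and aryl group are fixed by an aromatic precursor. The demand is a partial hydrogenation that stops at the ketone.

**4 to 3.** The N–CH3 bond is cut. It activates the ring for reduction and is the N-methyl group of the target. The demand is alkylation on N and not on O.

**3 to 1 and 2.** The C8–C4' bond is cut as an sp2–sp2 biaryl bond. Both partners are commercial. The gain is that the hindered bond is made by cross-coupling and not by attack on a saturated carbon. The demand is a catalyst that couples a doubly ortho-substituted boronic acid before it loses boron.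

## Other disconnections considered

**Alternative 1:** (the first that comes to mind) The C8–C4' bond is cut as an acid-mediated condensation of 1,3,5-trimethoxybenzene with 1-methylpiperidin-4-one to tetrahydropyridine A1. Hydroboration–oxidation then gives the racemic trans alcohol A2, which is oxidised to ketone 6, reduced to the racemic cis alcohol and resolved as a salt. The forward key step is the electrophilic aromatic substitution with dehydration. Hydroboration is a syn addition and therefore has to give the trans isomer, so an oxidation–reduction pair is needed only to correct C3'. Nothing controls the absolute configuration, so half of the material is lost at the resolution. The chosen plan reaches 7 from 6 in one step with both centres set.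

**Alternative 2:** The C8–C4' bond is cut as an asymmetric conjugate addition (Hayashi–Miyaura type, [Rh(cod)Cl]2 with a chiral diphosphine) of 2 to 1-methyl-5,6-dihydropyridin-2(1H)-one, giving lactam A3. Enolate hydroxylation then gives the hydroxy lactam A4, and lactam reduction follows. The forward key step is the rhodium-catalysed 1,4-addition. A doubly ortho-substituted, electron-rich arylboronic acid is expected to lose boron faster than it inserts into the enone. Hydroxylation anti to the aryl group must give the trans isomer A4, so the two centres are set one at a time and one of them wrongly. An inversion step would again be needed, and the route is longer.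

**Alternative 3:** The C8–C4' bond is cut as an anti opening of the enantiopure epoxide A5 at C4' by a (2,4,6-trimethoxyphenyl)cuprate, giving the trans alcohol A6. Ring C would then be built as in the chosen route, and a final Mitsunobu esterification with 13 would invert C3' and place the angelate in one step. The forward key step is the epoxide opening. The substrate does not dictate attack at C4' over C3', and A5 needs an asymmetric synthesis of its own. In the Mitsunobu step the amine beta to the activated oxygen is expected to close an aziridinium ion, which leads to ring-contracted pyrrolidines. Displacement at a carbon flanked by the doubly ortho-substituted aryl group should also be slow against elimination. The chosen plan never makes O3' a leaving group.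

Key step: step 4

## Route

Step 1
Reactants: 1 4-bromopyridin-3-ol; 2 (2,4,6-trimethoxyphenyl)boronic acid
Product: 3 4-(2,4,6-trimethoxyphenyl)pyridin-3-ol
Conditions: Pd(OAc)2 (3 mol %), SPhos (6 mol %), K3PO4 (3 equiv), 2 (1.5 equiv), toluene/H2O, 90 °C
Reagents that add atoms: none
Why: Suzuki–Miyaura coupling; the bulky dialkylbiarylphosphine gives a monoligated zerovalent palladium species that should couple a doubly ortho-substituted boronic acid faster than it loses boron, and the halide position of 1 fixes the aryl group at C4 next to the oxygen.

Step 2
Reactants: 3 4-(2,4,6-trimethoxyphenyl)pyridin-3-ol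
Product: 4 3-hydroxy-1-methyl-4-(2,4,6-trimethoxyphenyl)pyridin-1-ium iodide
Conditions: MeI (3 equiv), acetone, 40 °C, sealed vessel
Reagents that add atoms: iodomethane, CI
Why: Menshutkin N-alkylation; without base the ring nitrogen of a neutral pyridin-3-ol is the nucleophile, so quaternisation on N is expected over O-methylation, and the salt should crystallise from the medium.

Step 3
Reactants: 4 3-hydroxy-1-methyl-4-(2,4,6-trimethoxyphenyl)pyridin-1-ium iodide
Product: 6 rac-1-methyl-4-(2,4,6-trimethoxyphenyl)piperidin-3-one, via enol tautomer 5 (not isolated)
Conditions: [Ir(cod)Cl]2 (1 mol %), PPh3 (4 mol %), NaHCO3 (1.1 equiv), H2 (40 bar), 1,2-dichloroethane, 40 °C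
Reagents that add atoms: none
Why: Homogeneous iridium-catalysed partial hydrogenation of a 3-hydroxypyridinium salt, a known way to piperidin-3-ones: hydride adds at C6 and C2 of the activated ring, the C3=C4 enol 5 remains, and its tautomerisation to 6 gives an isolated ketone that this catalyst should not reduce; C4 is formed racemic, which is what step 4 needs.

Step 4
Reactants: 6 rac-1-methyl-4-(2,4,6-trimethoxyphenyl)piperidin-3-one
Product: 7 (3S,4R)-1-methyl-4-(2,4,6-trimethoxyphenyl)piperidin-3-ol
Conditions: RuCl2[(S)-binap][(R,R)-dpen] (1 mol %), tBuOK (10 mol %), H2 (10 bar), iPrOH, 25 °C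
Reagents that add atoms: none
Why: Hydrogenative dynamic kinetic resolution: tBuOK converts the precatalyst into the RuH2(diphosphine)(diamine) species, which passes hydride from ruthenium and a proton from N–H to the C3=O group in an outer-sphere six-membered transition state, and the same base interconverts (4R)-6 and (4S)-6 through the C3–C4 enolate (the enolate towards C2 is not stereogenic and does no harm). The closest known reaction type is the base-assisted asymmetric hydrogenation of racemic 2-aryl- and 2-alkylcyclohexanones to cis-2-substituted cyclohexanols with this catalyst family. No ring is closed. C4' is set by the catalyst, which should reduce the (4R) ketone faster while the (4S) ketone is fed back by enolisation. C3' is set by substrate and catalyst together: hydride enters along the equatorial direction of the chair that has the aryl group equatorial, so the new C3–O bond is axial and cis to the aryl group, the sense that bulky hydride donors are also expected to show on this ketone. The step needs epimerisation at C4 to be faster than reduction, which the alkoxide base and the slow reduction of a ketone crowded by the doubly ortho-substituted aryl group should secure, and it needs C=O reduction over arene reduction, which is inherent in the outer-sphere mechanism. The tertiary amine has no N–H and should not bind the coordinatively saturated ruthenium centre.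

Step 5
Reactants: 7 (3S,4R)-1-methyl-4-(2,4,6-trimethoxyphenyl)piperidin-3-ol
Product: 8 (3S,4R)-4-(3-acetyl-2-hydroxy-4,6-dimethoxyphenyl)-1-methylpiperidin-3-yl acetate
Conditions: Ac2O (10 equiv), BF3·OEt2 (8 equiv), CH2Cl2, 0 °C to rt; aq. Na2CO3
Reagents that add atoms: acetic anhydride, CC(=O)OC(C)=O
Why: Friedel–Crafts acetylation of the activated arene (its two free positions are equivalent) with O-acetylation of O3', followed in the same flask by chelation-assisted cleavage of one ortho methyl ether; the methoxy group squeezed between the acetyl and piperidinyl groups is twisted out of the ring plane and should be the one lost, which later places the piperidine at C8 and not at C6.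

Step 6
Reactants: 8 (3S,4R)-4-(3-acetyl-2-hydroxy-4,6-dimethoxyphenyl)-1-methylpiperidin-3-yl acetate
Product: 10 8-[(3S,4R)-3-hydroxy-1-methylpiperidin-4-yl]-5,7-dimethoxy-2-methyl-4H-chromen-4-one, via 1,3-diketone 9 (not isolated)
Conditions: NaH (6 equiv), EtOAc (excess), THF, reflux; then conc. HCl, rt; aq. NaHCO3
Reagents that add atoms: ethyl acetate, CCOC(C)=O
Why: Crossed Claisen condensation of the methyl ketone enolate with ethyl acetate gives diketone 9, the ethoxide released removes the O-acetyl group, and acid closes the pyranone by 6-exo-trig attack of the phenol on the distal carbonyl followed by dehydration; no stereocentre is touched.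

Step 7
Reactants: 10 8-[(3S,4R)-3-hydroxy-1-methylpiperidin-4-yl]-5,7-dimethoxy-2-methyl-4H-chromen-4-one
Product: 11 5,7-dihydroxy-8-[(3S,4R)-3-hydroxy-1-methylpiperidin-4-yl]-2-methyl-4H-chromen-4-one
Conditions: pyridine hydrochloride (20 equiv), melt, 180 °C; then aq. NaHCO3 to pH 8
Reagents that add atoms: none
Why: SN2 demethylation of the protonated aryl methyl ethers by chloride; chromenones, N-methylpiperidines and secondary alcohols are of the kind that tolerates this melt, and the step stands before the esterification because no angelate would survive it.

Step 8
Reactants: 11 5,7-dihydroxy-8-[(3S,4R)-3-hydroxy-1-methylpiperidin-4-yl]-2-methyl-4H-chromen-4-one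
Product: 12 5-hydroxy-8-[(3S,4R)-3-hydroxy-1-methylpiperidin-4-yl]-2-methyl-7-{[tri(propan-2-yl)silyl]oxy}-4H-chromen-4-one
Conditions: iPr3SiCl (1.1 equiv), Et3N (1.5 equiv), DMF, 0 °C to rt
Reagents that add atoms: chlorotri(propan-2-yl)silane, CC(C)[Si](Cl)(C(C)C)C(C)C
Why: O-silylation under acidity control: the 7-OH is a vinylogous carboxylic acid and reacts as its phenoxide, whereas the 5-OH is held in a hydrogen bond to C4=O and the axial 3'-OH is too hindered for the bulky silyl chloride without a nucleophilic catalyst.

Step 9
Reactants: 12 5-hydroxy-8-[(3S,4R)-3-hydroxy-1-methylpiperidin-4-yl]-2-methyl-7-{[tri(propan-2-yl)silyl]oxy}-4H-chromen-4-one; 13 (2Z)-2-methylbut-2-enoic acid (angelic acid)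
Product: 14 (3S,4R)-4-(5-hydroxy-2-methyl-4-oxo-7-{[tri(propan-2-yl)silyl]oxy}-4H-chromen-8-yl)-1-methylpiperidin-3-yl (2Z)-2-methylbut-2-enoate
Conditions: 13 (3 equiv), 2,4,6-trichlorobenzoyl chloride (3 equiv), Et3N (6 equiv), toluene, rt, 2 h; then 12, 80 °C
Reagents that add atoms: none
Why: Yamaguchi-type esterification through the mixed anhydride, which is attacked at the angeloyl carbonyl because the other carbonyl is shielded by two ortho chlorines; leaving out any nucleophilic catalyst closes the conjugate addition–elimination path from the Z-enoate to the E-isomer, and the C3'–O bond is not broken, so the (3S) configuration is retained.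

Step 10
Reactants: 14 (3S,4R)-4-(5-hydroxy-2-methyl-4-oxo-7-{[tri(propan-2-yl)silyl]oxy}-4H-chromen-8-yl)-1-methylpiperidin-3-yl (2Z)-2-methylbut-2-enoate
Product: 15 (3S,4R)-4-(5,7-dihydroxy-2-methyl-4-oxo-4H-chromen-8-yl)-1-methylpiperidin-3-yl (2Z)-2-methylbut-2-enoate
Conditions: Bu4NF (1.2 equiv), AcOH (1.5 equiv), THF, 0 °C
Reagents that add atoms: none
Why: Fluoride-induced desilylation; the aryloxide para to the pyranone carbonyl is a good leaving group on silicon, so the buffered, nearly neutral reagent should cleave the O7–Si bond in the cold without touching the ester or the Z-alkene.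

## Compound list

1 | 4-bromopyridin-3-ol | Oc1cnccc1Br | starting material
2 | (2,4,6-trimethoxyphenyl)boronic acid | COc1cc(OC)c(B(O)O)c(OC)c1 | starting material
3 | 4-(2,4,6-trimethoxyphenyl)pyridin-3-ol | COc1cc(OC)c(-c2ccncc2O)c(OC)c1 | intermediate
4 | 3-hydroxy-1-methyl-4-(2,4,6-trimethoxyphenyl)pyridin-1-ium iodide | C[n+]1ccc(-c2c(OC)cc(OC)cc2OC)c(O)c1.[I-] | intermediate
5 | 1-methyl-4-(2,4,6-trimethoxyphenyl)-1,2,5,6-tetrahydropyridin-3-ol (enol tautomer, not isolated) | CN1CCC(c2c(OC)cc(OC)cc2OC)=C(O)C1 | intermediate
6 | rac-1-methyl-4-(2,4,6-trimethoxyphenyl)piperidin-3-one | CN1CCC(c2c(OC)cc(OC)cc2OC)C(=O)C1 | intermediate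
7 | (3S,4R)-1-methyl-4-(2,4,6-trimethoxyphenyl)piperidin-3-ol | O[C@@H]1CN(C)CC[C@@H]1c1c(OC)cc(OC)cc1OC | intermediate
8 | (3S,4R)-4-(3-acetyl-2-hydroxy-4,6-dimethoxyphenyl)-1-methylpiperidin-3-yl acetate | CC(=O)O[C@@H]1CN(C)CC[C@@H]1c1c(OC)cc(OC)c(C(C)=O)c1O | intermediate
9 | 1-{2-hydroxy-3-[(3S,4R)-3-hydroxy-1-methylpiperidin-4-yl]-4,6-dimethoxyphenyl}butane-1,3-dione (not isolated) | O[C@@H]1CN(C)CC[C@@H]1c1c(OC)cc(OC)c(C(=O)CC(C)=O)c1O | intermediate
10 | 8-[(3S,4R)-3-hydroxy-1-methylpiperidin-4-yl]-5,7-dimethoxy-2-methyl-4H-chromen-4-one | O[C@@H]1CN(C)CC[C@@H]1c1c(OC)cc(OC)c2c(=O)cc(C)oc12 | intermediate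
11 | 5,7-dihydroxy-8-[(3S,4R)-3-hydroxy-1-methylpiperidin-4-yl]-2-methyl-4H-chromen-4-one | O[C@@H]1CN(C)CC[C@@H]1c1c(O)cc(O)c2c(=O)cc(C)oc12 | intermediate
12 | 5-hydroxy-8-[(3S,4R)-3-hydroxy-1-methylpiperidin-4-yl]-2-methyl-7-{[tri(propan-2-yl)silyl]oxy}-4H-chromen-4-one | O[C@@H]1CN(C)CC[C@@H]1c1c(O[Si](C(C)C)(C(C)C)C(C)C)cc(O)c2c(=O)cc(C)oc12 | intermediate
13 | (2Z)-2-methylbut-2-enoic acid (angelic acid) | C/C=C(/C)C(=O)O | starting material
14 | (3S,4R)-4-(5-hydroxy-2-methyl-4-oxo-7-{[tri(propan-2-yl)silyl]oxy}-4H-chromen-8-yl)-1-methylpiperidin-3-yl (2Z)-2-methylbut-2-enoate | C/C=C(/C)C(=O)O[C@@H]1CN(C)CC[C@@H]1c1c(O[Si](C(C)C)(C(C)C)C(C)C)cc(O)c2c(=O)cc(C)oc12 | intermediate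
15 | (3S,4R)-4-(5,7-dihydroxy-2-methyl-4-oxo-4H-chromen-8-yl)-1-methylpiperidin-3-yl (2Z)-2-methylbut-2-enoate | C/C=C(/C)C(=O)O[C@@H]1CN(C)CC[C@@H]1c1c(O)cc(O)c2c(=O)cc(C)oc12 | target

## Step count and least certain steps

Total step count: 10. Longest linear sequence: 10 steps (from 1 and 2 to 15); 13 enters at step 9.

**Step 4 (key step).** Reduction may outrun epimerisation at C4', which would leave a plain kinetic resolution. The doubly ortho-substituted aryl group may also crowd the catalyst pocket and erode enantiomer selection or the cis preference. The alpha-amino ketone may self-condense under base. Fallback: setting out from 6, reduction with LiBH(sBu)3 in THF at −78 °C should give racemic cis-1-methyl-4-(2,4,6-trimethoxyphenyl)piperidin-3-ol F1. This is resolved by crystallisation of its salt with O,O'-dibenzoyltartaric acid, the hydrogen dibenzoyltartrate of the (3S,4R) base F2 (the acid is taken as whichever enantiomer makes this salt the less soluble). Liberation of the base with aqueous Na2CO3 comes back to the route at 7. The unwanted enantiomer can be returned to 6 by Swern oxidation.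

**Step 3.** Reduction may continue to the alcohol or stall at a dihydropyridine, and iodide or the bulky C4 substituent may slow the catalyst. Fallback: setting out from 4, NaBH4 in MeOH (0 °C to rt) reduces the pyridinium salt through 5 and 6 to racemic 1-methyl-4-(2,4,6-trimethoxyphenyl)piperidin-3-ol F3 as a cis/trans mixture. Swern oxidation ((COCl)2, DMSO, Et3N, −78 °C) of the mixture comes back to the route at 6.

**Step 9.** The Z-enoate may isomerise to the E-isomer during activation or at 80 °C. The hindered axial alcohol may also acylate incompletely, and the chelated O5 may be acylated in part. Fallback: setting out from 12, the Z-alkene is built after the ester bond. Coupling of 12 with 2-[bis(2,2,2-trifluoroethoxy)phosphoryl]propanoic acid (DCC, CH2Cl2) gives (3S,4R)-4-(5-hydroxy-2-methyl-4-oxo-7-{[tri(propan-2-yl)silyl]oxy}-4H-chromen-8-yl)-1-methylpiperidin-3-yl 2-[bis(2,2,2-trifluoroethoxy)phosphoryl]propanoate F4. A Still–Gennari olefination with acetaldehyde (KN(SiMe3)2, 2.2 equiv to allow for the 5-OH, 18-crown-6, THF, −78 °C) should then give the Z-trisubstituted enoate and comes back to the route at 14.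

**Step 1.** Loss of boron from 2 may outpace transmetalation, and the pyridinolate may bind the catalyst. Fallback: setting out from 1, 1,3,5-trimethoxybenzene is lithiated (n-BuLi, THF, 0 °C) and transmetalated with ZnCl2 to chlorido(2,4,6-trimethoxyphenyl)zinc F5. A Negishi coupling with the sodium salt of 1 (NaH; Pd(OAc)2, SPhos, THF, 60 °C) comes back to the route at 3.

**Step 8.** Site selectivity may be lost (silylation at O3'), or the aryl silyl ether may be lost at 80 °C in step 9. Fallback: setting out from 11, an excess of the mixed anhydride of step 9 acylates both O7 and O3' to give (3S,4R)-4-(5-hydroxy-2-methyl-7-{[(2Z)-2-methylbut-2-enoyl]oxy}-4-oxo-4H-chromen-8-yl)-1-methylpiperidin-3-yl (2Z)-2-methylbut-2-enoate F6. Mild methanolysis (NH4OAc, aqueous MeOH, rt) should cleave only the far more labile phenolic ester and comes back to the route at 15.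

## Further compounds

F1 | step 4 | rac-(3S,4R)-1-methyl-4-(2,4,6-trimethoxyphenyl)piperidin-3-ol (racemic cis) | O[C@@H]1CN(C)CC[C@@H]1c1c(OC)cc(OC)cc1OC
F2 | step 4 | (3S,4R)-3-hydroxy-1-methyl-4-(2,4,6-trimethoxyphenyl)piperidin-1-ium 2,3-bis(benzoyloxy)-3-carboxypropanoate (one enantiomer of the dibenzoyltartrate, its stereocentres left unspecified in the SMILES) | O[C@@H]1C[NH+](C)CC[C@@H]1c1c(OC)cc(OC)cc1OC.OC(=O)C(OC(=O)c1ccccc1)C(OC(=O)c1ccccc1)C([O-])=O
F3 | step 3 | 1-methyl-4-(2,4,6-trimethoxyphenyl)piperidin-3-ol (racemic, cis/trans mixture) | CN1CCC(c2c(OC)cc(OC)cc2OC)C(O)C1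
F4 | step 9 | (3S,4R)-4-(5-hydroxy-2-methyl-4-oxo-7-{[tri(propan-2-yl)silyl]oxy}-4H-chromen-8-yl)-1-methylpiperidin-3-yl 2-[bis(2,2,2-trifluoroethoxy)phosphoryl]propanoate (both epimers at the phosphonate carbon) | CC(C(=O)O[C@@H]1CN(C)CC[C@@H]1c1c(O[Si](C(C)C)(C(C)C)C(C)C)cc(O)c2c(=O)cc(C)oc12)P(=O)(OCC(F)(F)F)OCC(F)(F)F
F5 | step 1 | chlorido(2,4,6-trimethoxyphenyl)zinc | COc1cc(OC)c([Zn]Cl)c(OC)c1
F6 | step 8 | (3S,4R)-4-(5-hydroxy-2-methyl-7-{[(2Z)-2-methylbut-2-enoyl]oxy}-4-oxo-4H-chromen-8-yl)-1-methylpiperidin-3-yl (2Z)-2-methylbut-2-enoate | C/C=C(/C)C(=O)O[C@@H]1CN(C)CC[C@@H]1c1c(OC(=O)/C(C)=C\C)cc(O)c2c(=O)cc(C)oc12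
A1 | alternative 1 | 1-methyl-4-(2,4,6-trimethoxyphenyl)-1,2,3,6-tetrahydropyridine | CN1CCC(c2c(OC)cc(OC)cc2OC)=CC1
A2 | alternative 1 | rac-(3R,4R)-1-methyl-4-(2,4,6-trimethoxyphenyl)piperidin-3-ol (racemic trans) | O[C@H]1CN(C)CC[C@@H]1c1c(OC)cc(OC)cc1OC
A3 | alternative 2 | (4S)-1-methyl-4-(2,4,6-trimethoxyphenyl)piperidin-2-one | C1C(=O)N(C)CC[C@@H]1c1c(OC)cc(OC)cc1OC
A4 | alternative 2 | (3R,4R)-3-hydroxy-1-methyl-4-(2,4,6-trimethoxyphenyl)piperidin-2-one (trans) | O[C@H]1C(=O)N(C)CC[C@@H]1c1c(OC)cc(OC)cc1OC
A5 | alternative 3 | (1S,6R)-3-methyl-7-oxa-3-azabicyclo[4.1.0]heptane | O1[C@H]2CN(C)CC[C@@H]12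
A6 | alternative 3 | (3R,4R)-1-methyl-4-(2,4,6-trimethoxyphenyl)piperidin-3-ol (trans) | O[C@H]1CN(C)CC[C@@H]1c1c(OC)cc(OC)cc1OC
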